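# Proposed total synthesis of CNP0511668.0 (compound 23) by construction of ring A from an aryloxyfuran

## The problem

Target 23 is a 19-membered macrocycle of four benzene rings joined alternately by two diaryl ether oxygens and two CH2CH2 bridges, in the order ring A–O–ring B–bridge 1–ring C–O–ring D–bridge 2–ring A. Ring A carries hydroxyls at A1 and A6, the ether oxygen to ring B at A5 and bridge 2 at A3; ring B is para-linked (oxygen at B1, bridge 1 at B4); ring C carries bridge 1 at C1, hydroxyls at C3 and C4 and the ether oxygen to ring D at C5; ring D is meta-linked (oxygen at D1, bridge 2 at D3). There is no stereocentre, so nothing has to be set or relayed, and the difficulties are regiochemical and topological. Rings A and C each hold three adjacent oxygens of which only an outer one is arylated, so three neighbouring oxygens have to be told apart. The two catechols oxidize readily to ortho-quinones and chelate transition metals, so they must stay masked through every basic or metal-mediated step and be released last, whereas the diaryl ethers and the saturated bridges are robust. The macrocycle must be closed at a bond whose formation tolerates high dilution and meets no competing reactive site. The feature that allows ring A to be built de novo is its pattern: oxygens at A5, A6 and A1, hydrogen at A2 and A4, carbon at A3. This is what a furan oxygenated at both β-carbons gives after a monosubstituted alkyne adds across its α-carbons, with the furan ring oxygen ending as the A1 hydroxyl.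

## Retrosynthesis

**23 from 22.** The four O–CH3 bonds at A1, A6, C3 and C4 are cut last. Methyl ethers are the smallest masks that survive copper, palladium, hydride and low-valent titanium. One kind of protecting group means one final operation. The forward step only has to cleave alkyl–oxygen bonds without touching the diaryl ethers.

**22 from 20 through 21.** The macrocycle is opened at the central C–C bond of bridge 2, giving dialdehyde 20 with one formyl group on ring A (A3) and one on ring D (D3). Closing at the ring C–O–ring D ether instead would need a second aryl halide and a protected phenol in a molecule that must first undergo a palladium coupling at a ring B bromide. Closing at the ring A ether would attack the most hindered oxygen. A carbonyl coupling has no such conflicts: stilbene 21 forms by reductive coupling and is hydrogenated to 22. The forward reaction must favour ring closure over oligomerization at high dilution.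

**20 from 18 through 19.** Both aldehydes come from methyl esters by reduction to diol 19 and benzylic oxidation. Keeping both carbons at the ester oxidation level means the two ends are processed together and tolerate the preceding palladium step.

**18 from 12 and 16 through 17.** Bridge 1 is cut at the B4–CH2 bond. The bromide of 12 is the only halide in either partner and styrene 16 supplies both bridge carbons through its 9-BBN adduct 17, so the bridge arrives saturated. A Wittig alternative would need an aldehyde, a phosphonium salt and a hydrogenation. This cut divides the molecule into an A–B half and a C–D half of similar size.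

**16 from 13 and 14 through 15.** The ring C–O–ring D ether is made intermolecularly, where it is easy: phenol 13 already has the C3, C4, C5 oxygen pattern with only the C5 oxygen free, and iodide 14 carries the future D3 carbon as an ester. Methylenation of the aldehyde of 15 then gives 16. No selectivity among the ring C oxygens is required.

**12 from 8 and 9 through 10 and 11 (key disconnection).** Ring A is taken apart at the A3–A4 and A1–A2 bonds, together with the bond that tied the A1 oxygen to A4 in the bridged adduct 10. This leads to 3-(4-bromophenoxy)-4-methoxyfuran 8 and methyl propiolate 9. Its merit is that the three ring A oxygens have three different origins and need no differentiation afterwards: the aryloxy group is placed on the furan, the methoxy group is the second furan substituent, and the furan ring oxygen emerges as a free phenol in 11, which is methylated to 12. The forward reaction needs one orientation of the alkyne and one direction of bridge opening. The bromine on the aryloxy group serves as the handle for bridge 1 and also weakens the donor strength of that oxygen, which helps the orientation.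

**8 from 4 and 5 through 6 and 7.** The two α-carboxyl groups of diacid 7 are removed retrosynthetically to diester 6, and the aryl–oxygen bond is cut to hydroxyfuran 4 and 1-bromo-4-iodobenzene 5. The esters hold the hydroxyfuran in its aromatic enol form and make the hydroxyl a phenol-like acid that can be arylated; the free 3-hydroxyfuran would not be a workable intermediate.

**4 from 1 and 2 through 3.** The furan ring of 3 is opened at both C–C bonds between the α- and β-carbons to dimethyl diglycolate 1 and dimethyl oxalate 2. Mono-methylation of the symmetric bis-enol 3 then gives 4; this is the only point at which two like oxygens must be distinguished.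

## Roads not taken

In this section the labels A1 to A7 stand for compounds of the alternatives, and ring positions are spelled out in words.

**Alternative 1:** The two aryl C–O bonds at position 1 of ring A and position 3 of ring C are cut last. The macrocyclic bis(O-aryl diethylcarbamate) A1, which lacks those two oxygens, would be lithiated twice ortho to the carbamates, borylated and oxidized to the bis(hydroxy carbamate) A2.
- Merits: every ring can be bought with its oxygens in place as simple mono-oxygenated aromatics; the only free ortho position of each carbamate is the right one; both catechols are completed in one operation.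
- Weak points: the step is a double lithiation of a large macrocycle with four benzylic CH2 groups and two diaryl ether oxygens that direct metalation to rings B and D. The lithiated carbamate can undergo an anionic ortho-Fries shift. All of this falls on the most advanced intermediate, and a forcing carbamate cleavage in the presence of free catechols still follows.
- Comparison: this road is better in its building blocks, since no ring is built and no trioxygenated pattern is needed early. Against that, the chosen plan places its uncertain step at step 6 of 15, on small molecules, and ends with hydrogenation and ether cleavage, which do not distinguish between positions.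

**Alternative 2:** The ether bond between position 5 of ring A and the bridging oxygen is cut, which also opens the macrocycle. The seco bis(halophenol) A3, with a 2,6-dibromophenol as ring A and a 2,6-dichlorophenol as ring B, would be oxidized with Tl(NO3)3 in methanol and reduced with zinc in acetic acid to give macrocycle A4.
- Merits: the hindered ether and the 19-membered ring are made together, in the manner of a biosynthetic phenol coupling, and the halogen pattern decides which phenol acts as nucleophile.
- Weak points: stoichiometric trivalent thallium; a ring larger than those for which this coupling is usually used. A4 still needs the bromide at position 1 of ring A converted to a hydroxyl, then the two ring B chlorides removed, in that order and without cross-reaction.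
- Comparison: in bond economy this road is better, doing in one step what the chosen plan does in steps 3 and 13. The chosen plan sets against it the absence of thallium and of halogen bookkeeping, and ring A oxygens that are fixed by construction rather than by a late substitution.

**Alternative 3:** Ring B is cut at the two bonds B1–B2 and B5–B6. The aryl ethynyl ether A5 would add to methyl coumalate A6, its terminal carbon bonding to C6 of the pyrone, and loss of CO2 would give the para-aryloxybenzoate A7, which holds rings A, B and D.
- Merits: the orientation of this cycloaddition is dependable, CO2 is the only by-product, and the ester is a ready handle for bridge 1.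
- Weak points: the benzannulation is spent on ring B, an unsubstituted para-phenylene. Ordinary ether-forming chemistry with a para-substituted benzoate reaches A7 in fewer steps than the preparation and cycloaddition of the sensitive A5.
- Comparison: the regiochemistry here is more secure than in the chosen key step, which rests on the donor difference between methoxy and aryloxy. The chosen plan sets against it that its cycloaddition builds the ring whose three adjacent oxygens must be differentiated, and does so by their origin.

Key step: step 6

Assumption: stilbene 21 is written as the Z isomer; should step 13 give the other alkene geometry, step 14 reduces it to the same compound 22.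

## Route

Step 1
Reactants: 1 dimethyl diglycolate; 2 dimethyl oxalate
Product: 3 dimethyl 3,4-dihydroxyfuran-2,5-dicarboxylate
Conditions: NaOMe (2.5 equiv), MeOH, reflux; then aq. HCl, 0 °C
Reagents that add atoms: none
Why: Hinsberg-type double Claisen condensation: each α-methylene of 1 is acylated by one ester carbonyl of 2 and the resulting 3,4-dioxo ring exists as the aromatic bis-enol; precipitation of the disodium salt drives the equilibrium.

Step 2
Reactants: 3 dimethyl 3,4-dihydroxyfuran-2,5-dicarboxylate
Product: 4 dimethyl 3-hydroxy-4-methoxyfuran-2,5-dicarboxylate
Conditions: Me2SO4 (1.0 equiv), KHCO3 (1.1 equiv), DMF, 40 °C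
Reagents that add atoms: dimethyl sulfate, COS(=O)(=O)OC
Why: O-alkylation of the mono-anion of an acidic bis-enol with a hard methylating agent; a weak base and one equivalent of electrophile should hold the reaction largely at the mono-ether, since the remaining hydroxyl of 4 is expected to be less acidic than the first hydroxyl of 3, and unchanged 3 and neutral bis-ether are separable by their acidity.

Step 3
Reactants: 4 dimethyl 3-hydroxy-4-methoxyfuran-2,5-dicarboxylate; 5 1-bromo-4-iodobenzene
Product: 6 dimethyl 3-(4-bromophenoxy)-4-methoxyfuran-2,5-dicarboxylate
Conditions: CuI (10 mol%), picolinic acid (20 mol%), K3PO4 (2 equiv), DMSO, 90 °C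
Reagents that add atoms: none
Why: Ullmann-type diaryl ether synthesis; the enolic hydroxyl of 4 behaves as an acidic phenol, and monovalent copper reacts with the C–I bond much faster than with the C–Br bond, so the bromide should be retained.

Step 4
Reactants: 6 dimethyl 3-(4-bromophenoxy)-4-methoxyfuran-2,5-dicarboxylate
Product: 7 3-(4-bromophenoxy)-4-methoxyfuran-2,5-dicarboxylic acid
Conditions: LiOH (4 equiv), THF/MeOH/H2O, 40 °C; then 1 M HCl, 0 °C
Reagents that add atoms: lithium hydroxide, [Li+].[OH-]
Why: Ester saponification; the aryl ether and enol ether are inert to hydroxide under these conditions, and the diacid is liberated cold because alkoxyfuran-2-carboxylic acids lose CO2 when warmed with acid.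

Step 5
Reactants: 7 3-(4-bromophenoxy)-4-methoxyfuran-2,5-dicarboxylic acid
Product: 8 3-(4-bromophenoxy)-4-methoxyfuran
Conditions: Ag2CO3 (10 mol%), AcOH (5 mol%), DMSO, 120 °C
Reagents that add atoms: none
Why: Silver-catalysed protodecarboxylation of heteroaryl carboxylic acids; both carboxyl groups sit on furan α-carbons next to donor oxygens, the arrangement that decarboxylates most readily, and the aryl bromide is inert to the silver salt; 8 is used at once because alkoxyfurans are sensitive to acid and air.

Step 6
Reactants: 8 3-(4-bromophenoxy)-4-methoxyfuran; 9 methyl propiolate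
Product: 11 methyl 3-(4-bromophenoxy)-5-hydroxy-4-methoxybenzoate, via oxanorbornadiene adduct 10 (not isolated)
Conditions: 9 (3 equiv), PhMe, 80 °C (sealed tube); then TFA (10 mol%), CH2Cl2, 0 °C to rt
Reagents that add atoms: none
Why: The electron-rich furan 8 and the electron-poor alkyne 9 combine in a normal-demand Diels–Alder reaction across the two furan α-carbons, closing the six-membered carbocycle of ring A by intermolecular (4+2) cycloaddition to give the 7-oxanorbornadiene 10, whose two bridgehead centres are fixed relative to each other by the bicycle, are racemic and vanish on aromatization, so no stereochemistry has to be controlled. The orientation needed is the one in which the α-carbon next to the methoxy-bearing carbon bonds to the unsubstituted alkyne terminus (the A1–A2 bond) and the α-carbon next to the aryloxy-bearing carbon bonds to the ester-bearing terminus (the A3–A4 bond); it is secured by methoxy being the stronger π-donor, which places the larger HOMO coefficient on its neighbouring α-carbon, while the 4-bromophenoxy oxygen shares its lone pair with an electron-poor arene. Acid then ionizes the bridge C–O bond at the bridgehead flanked by the ester-bearing and aryloxy-bearing carbons, because that cation is delocalized onto the methoxy-bearing carbon as an oxocarbenium ion and onto the hydrogen-bearing alkene carbon, whereas the other cleavage would place charge on the ester-bearing carbon and on the less donating aryloxy carbon. The oxygen therefore stays on the other bridgehead, and loss of that proton should give phenol 11 with the hydroxyl at A1. The closest known reaction type is the cycloaddition of 3,4-dialkoxyfurans with acetylenic esters followed by acid isomerization of the oxanorbornadiene to a hydroxybenzoate. An excess of 9 at moderate temperature counters the reversibility of furan cycloadditions, and the acid is added only after the diene is consumed so that the enol ethers of 8 are not hydrolysed.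

Step 7
Reactants: 11 methyl 3-(4-bromophenoxy)-5-hydroxy-4-methoxybenzoate
Product: 12 methyl 3-(4-bromophenoxy)-4,5-dimethoxybenzoate
Conditions: MeI, K2CO3, DMF, rt
Reagents that add atoms: iodomethane, CI
Why: Williamson ether synthesis at the only acidic site, the A1 phenol; the new methyl ether matches the other three masked hydroxyls so that all are cleaved together in step 15.

Step 8
Reactants: 13 3-hydroxy-4,5-dimethoxybenzaldehyde; 14 methyl 3-iodobenzoate
Product: 15 methyl 3-(5-formyl-2,3-dimethoxyphenoxy)benzoate
Conditions: CuI (10 mol%), N,N-dimethylglycine hydrochloride (30 mol%), Cs2CO3 (2 equiv), 1,4-dioxane, 90 °C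
Reagents that add atoms: none
Why: Ullmann diaryl ether coupling of an electron-poor, unhindered aryl iodide with an electron-rich phenoxide, the favourable polarity for copper catalysis; the ortho-methoxy group is tolerated with an amino acid ligand, and the aldehyde and ester are spectators under carbonate.

Step 9
Reactants: 15 methyl 3-(5-formyl-2,3-dimethoxyphenoxy)benzoate
Product: 16 methyl 3-(5-ethenyl-2,3-dimethoxyphenoxy)benzoate
Conditions: Ph3PCH3Br (1.3 equiv), KOtBu (1.25 equiv), THF, 0 °C
Reagents that add atoms: methyltriphenylphosphonium bromide, C[P+](c1ccccc1)(c1ccccc1)c1ccccc1.[Br-]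
Why: Wittig methylenation; the unstabilized ylide adds to the aldehyde far faster than to the aryl ester at 0 °C.

Step 10
Reactants: 16 methyl 3-(5-ethenyl-2,3-dimethoxyphenoxy)benzoate; 12 methyl 3-(4-bromophenoxy)-4,5-dimethoxybenzoate
Product: 18 methyl 3-[4-(2-{3,4-dimethoxy-5-[3-(methoxycarbonyl)phenoxy]phenyl}ethyl)phenoxy]-4,5-dimethoxybenzoate, via B-alkyl-9-BBN borane 17 (not isolated)
Conditions: 16, 9-BBN dimer (0.6 equiv), THF, rt; then 12, PdCl2(dppf) (5 mol%), K3PO4 (3 equiv), DMF/H2O, 60 °C
Reagents that add atoms: none
Why: Anti-Markovnikov hydroboration of the styrene by 9-BBN followed by B-alkyl Suzuki–Miyaura coupling; the bromide of 12 is the only carbon–halogen bond present, the bidentate ferrocenylphosphine suppresses β-hydride elimination, and methyl esters withstand aqueous phosphate at this temperature.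

Step 11
Reactants: 18 the diester from step 10
Product: 19 {3-[4-(2-{3-[3-(hydroxymethyl)phenoxy]-4,5-dimethoxyphenyl}ethyl)phenoxy]-4,5-dimethoxyphenyl}methanol
Conditions: LiAlH4, THF, 0 °C to rt
Reagents that add atoms: none
Why: Hydride reduction of both aryl esters to benzylic alcohols in one operation; no halide or other reducible group remains.

Step 12
Reactants: 19 the bis(benzylic alcohol) from step 11
Product: 20 3-[4-(2-{3-(3-formylphenoxy)-4,5-dimethoxyphenyl}ethyl)phenoxy]-4,5-dimethoxybenzaldehyde
Conditions: activated MnO2 (excess), CH2Cl2, rt
Reagents that add atoms: none
Why: Selective oxidation of benzylic alcohols by MnO2, which stops at the aldehyde and leaves ethers untouched.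

Step 13
Reactants: 20 the dialdehyde from step 12
Product: 21 macrocyclic (Z)-stilbene, the 19-membered ring A–O–ring B–CH2CH2–ring C–O–ring D–CH=CH–ring A with methoxy groups at A1, A6, C3 and C4
Conditions: TiCl4, Zn dust, pyridine, THF, reflux; 20 added over 12 h by syringe pump (final ca. 2 mM); then aq. K2CO3
Reagents that add atoms: none
Why: Intramolecular McMurry reductive coupling of two aryl aldehydes on low-valent titanium, which joins the two formyl carbons as the CH=CH unit and leaves bridge 1 as the two-carbon chain it already is; slow addition keeps the dialdehyde dilute so that closure of the 19-membered ring competes with oligomerization, a mode of closure with precedent for macrocyclic bis(bibenzyl) skeletons, and methyl and diaryl ethers are inert to the reagent.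

Step 14
Reactants: 21 the macrocyclic stilbene from step 13
Product: 22 tetra-O-methyl ether of 23 (methoxy groups at A1, A6, C3 and C4; both bridges CH2CH2)
Conditions: H2 (1 atm), Pd/C, EtOAc/THF, rt
Reagents that add atoms: none
Why: Catalytic hydrogenation of the stilbene double bond, an addition of H2 that splits nothing off; the molecule holds no benzyl ether, halide or other hydrogenolysable group, and either alkene isomer gives the same product.

Step 15
Reactants: 22 the tetramethyl ether from step 14
Product: 23 CNP0511668.0, the target tetraphenol
Conditions: BBr3 (8 equiv), CH2Cl2, −78 °C to rt; then H2O, 0 °C, under argon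
Reagents that add atoms: none
Why: Lewis acid cleavage of aryl methyl ethers by BBr3, which attacks the methyl carbon and leaves the diaryl ether bonds intact; work-up under inert gas protects the two catechols from oxidation.

## Compound list

1 | dimethyl diglycolate (dimethyl 2,2'-oxydiacetate) | COC(=O)COCC(=O)OC | starting material
2 | dimethyl oxalate | COC(=O)C(=O)OC | starting material
3 | dimethyl 3,4-dihydroxyfuran-2,5-dicarboxylate | COC(=O)c1oc(C(=O)OC)c(O)c1O | intermediate
4 | dimethyl 3-hydroxy-4-methoxyfuran-2,5-dicarboxylate | COC(=O)c1oc(C(=O)OC)c(OC)c1O | intermediate
5 | 1-bromo-4-iodobenzene | Brc1ccc(I)cc1 | starting material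
6 | dimethyl 3-(4-bromophenoxy)-4-methoxyfuran-2,5-dicarboxylate | COC(=O)c1oc(C(=O)OC)c(OC)c1Oc1ccc(Br)cc1 | intermediate
7 | 3-(4-bromophenoxy)-4-methoxyfuran-2,5-dicarboxylic acid | OC(=O)c1oc(C(=O)O)c(OC)c1Oc1ccc(Br)cc1 | intermediate
8 | 3-(4-bromophenoxy)-4-methoxyfuran | COc1cocc1Oc1ccc(Br)cc1 | intermediate
9 | methyl propiolate | COC(=O)C#C | starting material
10 | methyl 6-(4-bromophenoxy)-5-methoxy-7-oxabicyclo[2.2.1]hepta-2,5-diene-2-carboxylate (racemic, one enantiomer drawn; not isolated) | COC(=O)C1=C[C@@H]2O[C@H]1C(Oc1ccc(Br)cc1)=C2OC | intermediate
11 | methyl 3-(4-bromophenoxy)-5-hydroxy-4-methoxybenzoate | COC(=O)c1cc(O)c(OC)c(c1)Oc1ccc(Br)cc1 | intermediate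
12 | methyl 3-(4-bromophenoxy)-4,5-dimethoxybenzoate | COC(=O)c1cc(OC)c(OC)c(c1)Oc1ccc(Br)cc1 | intermediate
13 | 3-hydroxy-4,5-dimethoxybenzaldehyde | O=Cc1cc(O)c(OC)c(OC)c1 | starting material
14 | methyl 3-iodobenzoate | COC(=O)c1cccc(I)c1 | starting material
15 | methyl 3-(5-formyl-2,3-dimethoxyphenoxy)benzoate | COC(=O)c1cccc(c1)Oc1cc(C=O)cc(OC)c1OC | intermediate
16 | methyl 3-(5-ethenyl-2,3-dimethoxyphenoxy)benzoate | COC(=O)c1cccc(c1)Oc1cc(C=C)cc(OC)c1OC | intermediate
17 | methyl 3-{5-[2-(9-borabicyclo[3.3.1]nonan-9-yl)ethyl]-2,3-dimethoxyphenoxy}benzoate (not isolated) | COC(=O)c1cccc(c1)Oc1cc(CCB2C3CCCC2CCC3)cc(OC)c1OC | intermediate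
18 | methyl 3-[4-(2-{3,4-dimethoxy-5-[3-(methoxycarbonyl)phenoxy]phenyl}ethyl)phenoxy]-4,5-dimethoxybenzoate | COC(=O)c1cc(OC)c(OC)c(c1)Oc1ccc(CCc2cc(OC)c(OC)c(c2)Oc2cccc(c2)C(=O)OC)cc1 | intermediate
19 | {3-[4-(2-{3-[3-(hydroxymethyl)phenoxy]-4,5-dimethoxyphenyl}ethyl)phenoxy]-4,5-dimethoxyphenyl}methanol | OCc1cc(OC)c(OC)c(c1)Oc1ccc(CCc2cc(OC)c(OC)c(c2)Oc2cccc(c2)CO)cc1 | intermediate
20 | 3-[4-(2-{3-(3-formylphenoxy)-4,5-dimethoxyphenyl}ethyl)phenoxy]-4,5-dimethoxybenzaldehyde | O=Cc1cc(OC)c(OC)c(c1)Oc1ccc(CCc2cc(OC)c(OC)c(c2)Oc2cccc(c2)C=O)cc1 | intermediate
21 | macrocyclic (Z)-stilbene: 19-membered ring A–O–ring B–CH2CH2–ring C–O–ring D–CH=CH–ring A, methoxy groups at A1, A6, C3, C4 | C1Cc2cc(OC)c(OC)c(c2)Oc2cccc(c2)/C=C\c2cc(OC)c(OC)c(c2)Oc2ccc1cc2 | intermediate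
22 | tetra-O-methyl ether of the target (methoxy groups at A1, A6, C3, C4; both bridges CH2CH2) | COc1cc2cc(c1OC)Oc1ccc(cc1)CCc1cc(OC)c(OC)c(c1)Oc1cccc(c1)CC2 | intermediate
23 | CNP0511668.0: 19-membered bis(bibenzyl) macrocycle ring A–O–ring B–CH2CH2–ring C–O–ring D–CH2CH2–ring A with hydroxyls at A1, A6, C3, C4 (no stereocentres) | Oc1cc2cc(c1O)Oc1ccc(cc1)CCc1cc(O)c(O)c(c1)Oc1cccc(c1)CC2 | target

## Step count and least certain steps

Total step count: 15. Longest linear sequence: 13 steps (steps 1–7, then 10–15); the ring C–ring D branch (steps 8 and 9) joins at step 10.

**Step 6 (key step).** The most likely failure is poor discrimination between the two orientations of the alkyne, because methoxy and 4-bromophenoxy differ only moderately as donors. The furan α-carbon may also add to the propiolate in conjugate fashion without ring closure, or the adduct may revert on heating.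

The fallback removes the regiochemical question by keeping the furan symmetrical and introducing the aryl group after ring A exists. It sets out from 3. Exhaustive O-methylation (Me2SO4, K2CO3, acetone) would give dimethyl 3,4-dimethoxyfuran-2,5-dicarboxylate F1. Saponification would give 3,4-dimethoxyfuran-2,5-dicarboxylic acid F2. Decarboxylation (Cu powder, quinoline, heat; no halide is present) would give 3,4-dimethoxyfuran F3. Cycloaddition of F3 with 9 can give only one orientation, the oxanorbornadiene methyl 5,6-dimethoxy-7-oxabicyclo[2.2.1]hepta-2,5-diene-2-carboxylate F4. Acid isomerizes it to methyl 3-hydroxy-4,5-dimethoxybenzoate F5. Copper-catalysed O-arylation of F5 with 5 (CuI, N,N-dimethylglycine hydrochloride, Cs2CO3, 1,4-dioxane) returns to the route at 12. F5 is also an article of commerce, which would shorten this rescue to one step.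

**Step 3.** The enolate of 4 is a weak and chelating nucleophile that can bind copper through the hydroxyl oxygen and the neighbouring ester. The coupling may therefore be sluggish, and raising the temperature would erode the selectivity for iodide over bromide.

The fallback needs no copper in the bond-forming step and sets out from 4. Nucleophilic aromatic substitution on 1-fluoro-4-nitrobenzene (K2CO3, DMF, 80 °C) would give dimethyl 3-methoxy-4-(4-nitrophenoxy)furan-2,5-dicarboxylate F6. Reduction (Fe, NH4Cl, EtOH/H2O) would give dimethyl 3-(4-aminophenoxy)-4-methoxyfuran-2,5-dicarboxylate F7. A Sandmeyer bromination (t-BuONO, CuBr2, MeCN) through the arenediazonium bromide 4-{[4-methoxy-2,5-bis(methoxycarbonyl)furan-3-yl]oxy}benzenediazonium bromide F8 returns to the route at 6.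

**Step 10.** Oxidative addition to the electron-rich aryl bromide may be slow enough for protodeboronation of the alkylborane or β-hydride elimination of the alkylpalladium intermediate to compete, and the esters may be partly hydrolysed by aqueous base.

The fallback forms bridge 1 as an alkene and sets out from 12 and 16. A Heck reaction (Pd(OAc)2, P(o-tol)3, Et3N, DMF, 100 °C) would give the stilbene methyl 3-(4-{(E)-2-[3,4-dimethoxy-5-(3-methoxycarbonylphenoxy)phenyl]ethenyl}phenoxy)-4,5-dimethoxybenzoate F9. Hydrogenation (H2, Pd/C) returns to the route at 18.

**Step 13.** Intermolecular coupling may outrun ring closure and give oligomers, or the reduction may stop at the pinacol stage.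

The fallback closes the same bond by metathesis and sets out from 20. Double Wittig methylenation (Ph3PCH3Br, KOtBu, THF) would give the bis-styrene 5-ethenyl-1-[4-(2-{3-(3-ethenylphenoxy)-4,5-dimethoxyphenyl}ethyl)phenoxy]-2,3-dimethoxybenzene F10. Ring-closing metathesis at high dilution with the second-generation Grubbs catalyst RuCl2(=CHPh)(PCy3)(SIMes) in CH2Cl2 at reflux should close the 19-membered ring with loss of ethene. The Z isomer of the ring-closed product is 21 itself, where the fallback returns to the route. An equilibrating metathesis may instead favour the E isomer of the macrocyclic stilbene F11; this is hydrogenated under the conditions of step 14 and then returns at 22.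

## Further compounds

F1 | step 6 | dimethyl 3,4-dimethoxyfuran-2,5-dicarboxylate | COC(=O)c1oc(C(=O)OC)c(OC)c1OC
F2 | step 6 | 3,4-dimethoxyfuran-2,5-dicarboxylic acid | OC(=O)c1oc(C(=O)O)c(OC)c1OC
F3 | step 6 | 3,4-dimethoxyfuran | COc1cocc1OC
F4 | step 6 | methyl 5,6-dimethoxy-7-oxabicyclo[2.2.1]hepta-2,5-diene-2-carboxylate (racemic, one enantiomer drawn) | COC(=O)C1=C[C@@H]2O[C@H]1C(OC)=C2OC
F5 | step 6 | methyl 3-hydroxy-4,5-dimethoxybenzoate | COC(=O)c1cc(O)c(OC)c(OC)c1
F6 | step 3 | dimethyl 3-methoxy-4-(4-nitrophenoxy)furan-2,5-dicarboxylate | COC(=O)c1oc(C(=O)OC)c(OC)c1Oc1ccc(cc1)[N+](=O)[O-]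
F7 | step 3 | dimethyl 3-(4-aminophenoxy)-4-methoxyfuran-2,5-dicarboxylate | COC(=O)c1oc(C(=O)OC)c(OC)c1Oc1ccc(N)cc1
F8 | step 3 | 4-{[4-methoxy-2,5-bis(methoxycarbonyl)furan-3-yl]oxy}benzenediazonium bromide | COC(=O)c1oc(C(=O)OC)c(OC)c1Oc1ccc(cc1)[N+]#N.[Br-]
F9 | step 10 | methyl 3-(4-{(E)-2-[3,4-dimethoxy-5-(3-methoxycarbonylphenoxy)phenyl]ethenyl}phenoxy)-4,5-dimethoxybenzoate | COC(=O)c1cc(OC)c(OC)c(c1)Oc1ccc(/C=C/c2cc(OC)c(OC)c(c2)Oc2cccc(c2)C(=O)OC)cc1
F10 | step 13 | 5-ethenyl-1-[4-(2-{3-(3-ethenylphenoxy)-4,5-dimethoxyphenyl}ethyl)phenoxy]-2,3-dimethoxybenzene | C=Cc1cc(OC)c(OC)c(c1)Oc1ccc(CCc2cc(OC)c(OC)c(c2)Oc2cccc(C=C)c2)cc1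
F11 | step 13 | E isomer of the macrocyclic stilbene (same connectivity as 21, (E)-CH=CH between ring D and ring A) | C1Cc2cc(OC)c(OC)c(c2)Oc2cccc(c2)/C=C/c2cc(OC)c(OC)c(c2)Oc2ccc1cc2
A1 | alternative 1 | macrocyclic bis(O-aryl N,N-diethylcarbamate): target skeleton without the oxygens at position 1 of ring A and position 3 of ring C, diethylcarbamates on the oxygens at position 6 of ring A and position 4 of ring C | CCN(CC)C(=O)Oc1ccc2cc1Oc1ccc(cc1)CCc1ccc(OC(=O)N(CC)CC)c(c1)Oc1cccc(c1)CC2
A2 | alternative 1 | macrocyclic bis(carbamate) with hydroxyls at position 1 of ring A and position 3 of ring C | Oc1cc2cc(c1OC(=O)N(CC)CC)Oc1ccc(cc1)CCc1cc(O)c(OC(=O)N(CC)CC)c(c1)Oc1cccc(c1)CC2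
A3 | alternative 2 | 2,6-dibromo-4-[2-(3-{5-[2-(3,5-dichloro-4-hydroxyphenyl)ethyl]-2,3-dimethoxyphenoxy}phenyl)ethyl]phenol | Oc1c(Br)cc(cc1Br)CCc1cccc(c1)Oc1cc(cc(OC)c1OC)CCc1cc(Cl)c(O)c(Cl)c1
A4 | alternative 2 | macrocyclic diaryl ether with hydroxyl at position 6 and bromide at position 1 of ring A, chlorides at positions 2 and 6 of ring B, methoxy groups at positions 3 and 4 of ring C | Brc1cc2cc(c1O)Oc1c(Cl)cc(cc1Cl)CCc1cc(OC)c(OC)c(c1)Oc1cccc(c1)CC2
A5 | alternative 3 | 1-(benzyloxy)-3-[2-(3-ethynyloxy-4,5-dimethoxyphenyl)ethyl]benzene | C#COc1cc(cc(OC)c1OC)CCc1cccc(OCc2ccccc2)c1
A6 | alternative 3 | methyl coumalate (methyl 2-oxo-2H-pyran-5-carboxylate) | COC(=O)C1=COC(=O)C=C1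
A7 | alternative 3 | methyl 4-(5-{2-[3-(benzyloxy)phenyl]ethyl}-2,3-dimethoxyphenoxy)benzoate | COC(=O)c1ccc(cc1)Oc1cc(cc(OC)c1OC)CCc1cccc(OCc2ccccc2)c1
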